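**Retrosynthetic overview**
- Last, two silyl ethers are removed; before that the ten-membered carbocycle and the ylidene butenolide are made together in one operation from an acyclic vinyl iodide/thioester (C–C bond from the butenolide β-carbon to the enol-lactone carbon, then enol-lactonisation).
- The vinyl iodide comes from a γ-acyloxy ynoate by iodo-aldol reaction with formaldehyde; the ynoate comes from asymmetric propiolate addition to an aldehyde (sets the ester-bearing carbinol) and esterification with the silylated side-chain acid.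
- The 3(2H)-furanone is made first, by Claisen acylation/cyclodehydration of an (S)-citramalic-acid-derived α-hydroxy methyl ketone (quaternary centre) with (S)-α-methyl-γ-butyrolactone (CHMe centre).
- Ring order: furanone, then carbocycle and butenolide together.

Assumption: the ligand antipodes named in steps 1 and 7 are the ones that give the S centres (the other antipode gives R), and 1-(tert-butyldimethylsilyloxy)propan-2-one is bought.

**Route**

Step 1
Reactants: 1 α-methylene-γ-butyrolactone (tulipalin A)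
Product: 2 (S)-3-methyldihydrofuran-2(3H)-one
Conditions: H2 (50 atm), Ru(OAc)2[(R)-BINAP] (0.5 mol %), CH2Cl2, 50 °C
Reagents that add atoms: none
Why: Noyori-type asymmetric hydrogenation of the exocyclic alkene with carbonyl chelation to ruthenium, the chiral diphosphine choosing the face that gives the S α-methyl centre (about 95% ee).

Step 2
Reactants: 3 (S)-citramalic acid
Product: 4 2-[(4S)-2,2,4-trimethyl-5-oxo-1,3-dioxolan-4-yl]acetic acid
Conditions: Me2C(OMe)2, TsOH (cat.), acetone, 25 °C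
Reagents that add atoms: 2,2-dimethoxypropane COC(C)(C)OC
Why: Acid-catalysed acetonide formation ties up the α-hydroxy acid as the five-membered 1,3-dioxolan-4-one and leaves the CH2CO2H free, without touching the quaternary S centre.

Step 3
Reactants: 4 2-[(4S)-2,2,4-trimethyl-5-oxo-1,3-dioxolan-4-yl]acetic acid
Product: 5 (3S)-3-hydroxy-3-methyl-4-oxopentanoic acid
Conditions: MeLi (2.1 equiv), THF, −78 °C; 1 M HCl work-up
Reagents that add atoms: methyllithium [Li]C
Why: The first MeLi makes the carboxylate and the second adds to the activated dioxolanone carbonyl to a lithium hemiketal that collapses on work-up to the methyl ketone and acetone (acyl substitution of an activated ester), with no stereocentre involved.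

Step 4
Reactants: 5 (3S)-3-hydroxy-3-methyl-4-oxopentanoic acid; 2 (S)-3-methyldihydrofuran-2(3H)-one
Product: 7 2-[(2S)-5-[(2S)-4-hydroxybutan-2-yl]-2-methyl-3-oxo-2,3-dihydrofuran-2-yl]acetic acid, via hydroxy diketone acid 6 (not isolated)
Conditions: LiN(iPr)2 (3.2 equiv), THF, −78 °C; add 2, −78 → −20 °C; then 2 M HCl, THF, 25 °C
Reagents that add atoms: none
Why: Claisen-type C-acylation of the methyl-ketone enolate of the trianion (its only enolisable site) by the lactone carbonyl opens the lactone to the α'-hydroxy-1,3-diketone, which cyclodehydrates in acid to the 3(2H)-furanone; both stereocentres come in with the partners and no new one is made.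

Step 5
Reactants: 7 2-[(2S)-5-[(2S)-4-hydroxybutan-2-yl]-2-methyl-3-oxo-2,3-dihydrofuran-2-yl]acetic acid
Product: 8 2-[(2S)-2-methyl-3-oxo-5-[(2S)-4-oxobutan-2-yl]-2,3-dihydrofuran-2-yl]acetic acid
Conditions: TEMPO (10 mol %), PhI(OAc)2 (1.1 equiv), CH2Cl2, 25 °C
Reagents that add atoms: none
Why: Oxoammonium (TEMPO) oxidation takes the primary alcohol to the aldehyde and leaves the acid and the furanone alone.

Step 6
Reactants: 8 2-[(2S)-2-methyl-3-oxo-5-[(2S)-4-oxobutan-2-yl]-2,3-dihydrofuran-2-yl]acetic acid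
Product: 9 S-ethyl 2-[(2S)-2-methyl-3-oxo-5-[(2S)-4-oxobutan-2-yl]-2,3-dihydrofuran-2-yl]ethanethioate
Conditions: EtSH (3 equiv), EDC·HCl (1.3 equiv), DMAP (10 mol %), CH2Cl2, 0 °C
Reagents that add atoms: ethanethiol CCS
Why: Carbodiimide (Steglich-type) thioesterification gives the S-ethyl thioester, which is inert in steps 7–11 and is the acyl donor in step 12.

Step 7
Reactants: 9 S-ethyl 2-[(2S)-2-methyl-3-oxo-5-[(2S)-4-oxobutan-2-yl]-2,3-dihydrofuran-2-yl]ethanethioate; 10 methyl propiolate
Product: 11 methyl (4S,6S)-6-[(5S)-5-[2-(ethylsulfanyl)-2-oxoethyl]-5-methyl-4-oxo-4,5-dihydrofuran-2-yl]-4-hydroxyhept-2-ynoate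
Conditions: Me2Zn (3 equiv), (R,R)-ProPhenol (20 mol %), Ph3PO (40 mol %), toluene, 4 °C; NH4Cl work-up
Reagents that add atoms: none
Why: Zinc–ProPhenol catalysed asymmetric alkynylation, in which the dinuclear zinc catalyst delivers the zinc alkynylide of 10 to one aldehyde face under catalyst control and so sets the S carbinol centre.

Step 8
Reactants: 12 1-(tert-butyldimethylsilyloxy)propan-2-one; 13 triethyl phosphonoacetate
Product: 14 ethyl (2E)-4-(tert-butyldimethylsilyloxy)-3-methylbut-2-enoate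
Conditions: NaH, THF, 0 → 25 °C; chromatography to remove the minor Z isomer
Reagents that add atoms: none
Why: Horner–Wadsworth–Emmons olefination with a stabilised phosphonate anion gives mainly the E enoate (CO2Et trans to CH2OTBS).

Step 9
Reactants: 14 ethyl (2E)-4-(tert-butyldimethylsilyloxy)-3-methylbut-2-enoate
Product: 15 (2E)-4-(tert-butyldimethylsilyloxy)-3-methylbut-2-enoic acid
Conditions: LiOH, THF/H2O, 25 °C; then 1 M HCl to pH 3, 0 °C
Reagents that add atoms: lithium hydroxide [Li+].[OH-]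
Why: Saponification, to which the silyl ether and the alkene geometry are stable.

Step 10
Reactants: 11 methyl (4S,6S)-6-[(5S)-5-[2-(ethylsulfanyl)-2-oxoethyl]-5-methyl-4-oxo-4,5-dihydrofuran-2-yl]-4-hydroxyhept-2-ynoate; 15 (2E)-4-(tert-butyldimethylsilyloxy)-3-methylbut-2-enoic acid
Product: 16 methyl (4S,6S)-4-{[(2E)-4-(tert-butyldimethylsilyloxy)-3-methylbut-2-enoyl]oxy}-6-[(5S)-5-[2-(ethylsulfanyl)-2-oxoethyl]-5-methyl-4-oxo-4,5-dihydrofuran-2-yl]hept-2-ynoate
Conditions: EDC·HCl (1.5 equiv), DMAP (0.2 equiv), CH2Cl2, 0 °C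
Reagents that add atoms: none
Why: Steglich esterification acylates the propargylic alcohol on oxygen, so the carbinol configuration is retained.

Step 11
Reactants: 16 methyl (4S,6S)-4-{[(2E)-4-(tert-butyldimethylsilyloxy)-3-methylbut-2-enoyl]oxy}-6-[(5S)-5-[2-(ethylsulfanyl)-2-oxoethyl]-5-methyl-4-oxo-4,5-dihydrofuran-2-yl]hept-2-ynoate
Product: 18 methyl (2Z,4S,6S)-4-{[(2E)-4-(tert-butyldimethylsilyloxy)-3-methylbut-2-enoyl]oxy}-2-[(tert-butyldimethylsilyloxy)methyl]-6-[(5S)-5-[2-(ethylsulfanyl)-2-oxoethyl]-5-methyl-4-oxo-4,5-dihydrofuran-2-yl]-3-iodohept-2-enoate, via iodo alcohol 17 (not isolated)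
Conditions: MgI2 (1.5 equiv), CH2O (anhydrous, THF solution), CH2Cl2, −20 → 0 °C; then TBSCl, imidazole, DMAP, 0 → 25 °C
Reagents that add atoms: magnesium diiodide I[Mg]I; formaldehyde C=O; tert-butyldimethylsilyl chloride CC(C)(C)[Si](C)(C)Cl
Why: Halo-aldol (β-iodo Morita–Baylis–Hillman) reaction in which iodide adds to the ynoate β-carbon and the magnesium allenolate is hydroxymethylated at the α-carbon by formaldehyde entering anti to iodine (as the proton does in NaI/AcOH hydroiodination of 2-ynoates), giving the Z tetrasubstituted alkene with iodine cis to CO2Me, and the magnesium alkoxide is silylated in the same flask.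

Step 12
Reactants: 18 methyl (2Z,4S,6S)-4-{[(2E)-4-(tert-butyldimethylsilyloxy)-3-methylbut-2-enoyl]oxy}-2-[(tert-butyldimethylsilyloxy)methyl]-6-[(5S)-5-[2-(ethylsulfanyl)-2-oxoethyl]-5-methyl-4-oxo-4,5-dihydrofuran-2-yl]-3-iodohept-2-enoate
Product: 21 bis(tert-butyldimethylsilyl) ether of the target, via alkenylzinc iodide 19 (not isolated), via macrocyclic keto ester 20 (not isolated)
Conditions: Zn dust (activated), LiCl, THF, 25 °C; then syringe-pump addition to PdCl2(PPh3)2 (10 mol %), toluene, 50 °C (1 mM final); then CSA (1.5 equiv), 70 °C; NH4Cl work-up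
Reagents that add atoms: none
Why: Proposed new method: zinc inserts into the activated β-iodoenoate to give a configurationally stable alkenylzinc, zerovalent palladium inserts into the thioester C–S bond and intramolecular transmetalation/reductive elimination closes the ten-membered carbocycle with retention of alkene geometry (closest known reaction: Fukuyama thioester–organozinc ketone coupling, here used as a macrocyclisation), after which acid enolises the new ketone toward its CH2 and the enol oxygen acylates the cis methyl ester (enol-lactonisation of a Z-4-oxo-2-enoate) to form the butenolide, the ring forcing the exocyclic alkene geometry; no stereocentre is formed or touched.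

Step 13
Reactants: 21 bis(tert-butyldimethylsilyl) ether of the target
Product: 22 CNP0288314.1
Conditions: HF·pyridine, pyridine, THF, 0 → 25 °C
Reagents that add atoms: none
Why: Fluoride cleavage of both primary silyl ethers under buffered conditions that leave the enol lactone, the two esters and all three stereocentres intact.

**Compound list** (names of 20–22 use germacrane numbering)

1 | α-methylene-γ-butyrolactone (3-methylenedihydrofuran-2(3H)-one) | C=C1CCOC1=O | starting material
2 | (S)-3-methyldihydrofuran-2(3H)-one | C[C@H]1CCOC1=O | intermediate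
3 | (S)-citramalic acid, (2S)-2-hydroxy-2-methylbutanedioic acid | OC(=O)C[C@](C)(O)C(O)=O | starting material
4 | 2-[(4S)-2,2,4-trimethyl-5-oxo-1,3-dioxolan-4-yl]acetic acid | O=C1[C@](C)(CC(O)=O)OC(C)(C)O1 | intermediate
5 | (3S)-3-hydroxy-3-methyl-4-oxopentanoic acid | CC(=O)[C@@](C)(O)CC(O)=O | intermediate
6 | (3S,7S)-3,9-dihydroxy-3,7-dimethyl-4,6-dioxononanoic acid | OCC[C@H](C)C(=O)CC(=O)[C@@](C)(O)CC(O)=O | intermediate
7 | 2-[(2S)-5-[(2S)-4-hydroxybutan-2-yl]-2-methyl-3-oxo-2,3-dihydrofuran-2-yl]acetic acid | OCC[C@H](C)C1=CC(=O)[C@](C)(CC(O)=O)O1 | intermediate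
8 | 2-[(2S)-2-methyl-3-oxo-5-[(2S)-4-oxobutan-2-yl]-2,3-dihydrofuran-2-yl]acetic acid | O=CC[C@H](C)C1=CC(=O)[C@](C)(CC(O)=O)O1 | intermediate
9 | S-ethyl 2-[(2S)-2-methyl-3-oxo-5-[(2S)-4-oxobutan-2-yl]-2,3-dihydrofuran-2-yl]ethanethioate | O=CC[C@H](C)C1=CC(=O)[C@](C)(CC(=O)SCC)O1 | intermediate
10 | methyl propiolate | C#CC(=O)OC | starting material
11 | methyl (4S,6S)-6-[(5S)-5-[2-(ethylsulfanyl)-2-oxoethyl]-5-methyl-4-oxo-4,5-dihydrofuran-2-yl]-4-hydroxyhept-2-ynoate | O[C@H](C#CC(=O)OC)C[C@H](C)C1=CC(=O)[C@](C)(CC(=O)SCC)O1 | intermediate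
12 | 1-(tert-butyldimethylsilyloxy)propan-2-one | CC(=O)CO[Si](C)(C)C(C)(C)C | starting material
13 | triethyl phosphonoacetate | CCOC(=O)CP(=O)(OCC)OCC | starting material
14 | ethyl (2E)-4-(tert-butyldimethylsilyloxy)-3-methylbut-2-enoate | C/C(=C\C(=O)OCC)CO[Si](C)(C)C(C)(C)C | intermediate
15 | (2E)-4-(tert-butyldimethylsilyloxy)-3-methylbut-2-enoic acid | C/C(=C\C(O)=O)CO[Si](C)(C)C(C)(C)C | intermediate
16 | methyl (4S,6S)-4-{[(2E)-4-(tert-butyldimethylsilyloxy)-3-methylbut-2-enoyl]oxy}-6-[(5S)-5-[2-(ethylsulfanyl)-2-oxoethyl]-5-methyl-4-oxo-4,5-dihydrofuran-2-yl]hept-2-ynoate | C/C(=C\C(=O)O[C@H](C#CC(=O)OC)C[C@H](C)C1=CC(=O)[C@](C)(CC(=O)SCC)O1)CO[Si](C)(C)C(C)(C)C | intermediate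
17 | methyl (2Z,4S,6S)-4-{[(2E)-4-(tert-butyldimethylsilyloxy)-3-methylbut-2-enoyl]oxy}-6-[(5S)-5-[2-(ethylsulfanyl)-2-oxoethyl]-5-methyl-4-oxo-4,5-dihydrofuran-2-yl]-2-(hydroxymethyl)-3-iodohept-2-enoate (present as its magnesium alkoxide) | OC/C(C(=O)OC)=C(/I)[C@@H](OC(=O)/C=C(\C)CO[Si](C)(C)C(C)(C)C)C[C@H](C)C1=CC(=O)[C@](C)(CC(=O)SCC)O1 | intermediate
18 | methyl (2Z,4S,6S)-4-{[(2E)-4-(tert-butyldimethylsilyloxy)-3-methylbut-2-enoyl]oxy}-2-[(tert-butyldimethylsilyloxy)methyl]-6-[(5S)-5-[2-(ethylsulfanyl)-2-oxoethyl]-5-methyl-4-oxo-4,5-dihydrofuran-2-yl]-3-iodohept-2-enoate | CC(C)(C)[Si](C)(C)OC/C(C(=O)OC)=C(/I)[C@@H](OC(=O)/C=C(\C)CO[Si](C)(C)C(C)(C)C)C[C@H](C)C1=CC(=O)[C@](C)(CC(=O)SCC)O1 | intermediate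
19 | alkenylzinc iodide of 18 (C–I replaced by C–ZnI, same alkene geometry and stereocentres) | CC(C)(C)[Si](C)(C)OC/C(C(=O)OC)=C(/[Zn]I)[C@@H](OC(=O)/C=C(\C)CO[Si](C)(C)C(C)(C)C)C[C@H](C)C1=CC(=O)[C@](C)(CC(=O)SCC)O1 | intermediate
20 | methyl (4S,7(11)Z,8S,10S)-13-(tert-butyldimethylsilyloxy)-8-{[(2E)-4-(tert-butyldimethylsilyloxy)-3-methylbut-2-enoyl]oxy}-1,4-epoxy-3,6-dioxogermacra-1,7(11)-dien-12-oate (ten-membered carbocycle, C6 ketone cis to CO2Me) | C/C(=C\C(=O)O[C@H]1C[C@H](C)C2=CC(=O)[C@](C)(CC(=O)/C1=C(/CO[Si](C)(C)C(C)(C)C)C(=O)OC)O2)CO[Si](C)(C)C(C)(C)C | intermediate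
21 | bis(tert-butyldimethylsilyl) ether of 22 (both primary hydroxyls silylated) | C/C(=C\C(=O)O[C@H]1C[C@H](C)C2=CC(=O)[C@](C)(/C=C3/OC(=O)C(CO[Si](C)(C)C(C)(C)C)=C31)O2)CO[Si](C)(C)C(C)(C)C | intermediate
22 | CNP0288314.1, (4S,5E,8S,10S)-1,4-epoxy-13-hydroxy-8-{[(2E)-4-hydroxy-3-methylbut-2-enoyl]oxy}-3-oxogermacra-1,5,7(11)-trien-12,6-olide | C/C(=C\C(=O)O[C@H]1C[C@H](C)C2=CC(=O)[C@](C)(/C=C3/OC(=O)C(CO)=C31)O2)CO | target

**Step count**
Total: 13 steps. Longest linear sequence: 10 steps (3 → 4 → 5 → 7 → 8 → 9 → 11 → 16 → 18 → 21 → 22).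

**Three steps most likely to fail**

Step 12 (macrocyclisation and butenolide formation). The ten-membered ring may not close, the alkenylzinc may lose the neighbouring allylic ester by β-elimination to an allene, or it may be protonated before it couples. The fallback sets out from 18 and avoids a carbanionic vinyl metal. Stannylation with (Me3Sn)2 and Pd(PPh3)4 in toluene gives methyl (2Z,4S,6S)-4-{[(2E)-4-(tert-butyldimethylsilyloxy)-3-methylbut-2-enoyl]oxy}-2-[(tert-butyldimethylsilyloxy)methyl]-6-[(5S)-5-[2-(ethylsulfanyl)-2-oxoethyl]-5-methyl-4-oxo-4,5-dihydrofuran-2-yl]-3-(trimethylstannyl)hept-2-enoate F6. This is cyclised under neutral Liebeskind–Srogl thioester–stannane conditions (Pd2(dba)3, tri(2-furyl)phosphine, CuO2PPh2 as the monovalent copper mediator, THF, high dilution). That comes back to the route at 20, which is lactonised with CSA to 21 as before.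

Step 11 (iodo-aldol on a β-substituted ynoate). The most probable failure is the opposite alkene isomer, with formaldehyde entering syn to iodine. The fallback sets out from 16 and gives up kinetic control of this alkene. The same conditions then give the (2E) isomer of 18 (iodine trans to CO2Me) F4. Its zinc/palladium cyclisation, which does not depend on the alkene geometry, gives the 7(11)E isomer of 20 (ketone trans to CO2Me) F5. Irradiation of F5 at 350 nm in toluene with CSA isomerises the tetrasubstituted enone–ester, and only the Z isomer can lactonise, so the mixture drains to the enol lactone. This comes back to the route at 21.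

Step 4 (trianion acylation by the lactone). The lactone is a sluggish acyl donor, proton transfer from its α-position to the enolate could erode the CHMe centre, and 7 may partly sit as a spiroketal tautomer (which step 5 would drain). The fallback sets out from 2 and 4 and reverses the roles of the partners. MeLi opens 2 to (3S)-5-hydroxy-3-methylpentan-2-one F1, which is silylated (TBSCl, imidazole) to (3S)-5-(tert-butyldimethylsilyloxy)-3-methylpentan-2-one F2. The kinetic methyl enolate of F2 (LiN(iPr)2, −78 °C) is acylated by the lithium carboxylate of the activated dioxolanone 4 to give (3S,7S)-9-(tert-butyldimethylsilyloxy)-3-hydroxy-3,7-dimethyl-4,6-dioxononanoic acid F3. Aqueous HCl removes the silyl group and cyclodehydrates, coming back to the route at 7.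

**Further compounds**
F1 | step 4 | (3S)-5-hydroxy-3-methylpentan-2-one | OCC[C@H](C)C(C)=O
F2 | step 4 | (3S)-5-(tert-butyldimethylsilyloxy)-3-methylpentan-2-one | CC(C)(C)[Si](C)(C)OCC[C@H](C)C(C)=O
F3 | step 4 | (3S,7S)-9-(tert-butyldimethylsilyloxy)-3-hydroxy-3,7-dimethyl-4,6-dioxononanoic acid | CC(C)(C)[Si](C)(C)OCC[C@H](C)C(=O)CC(=O)[C@@](C)(O)CC(O)=O
F4 | step 11 | (2E) isomer of 18 (iodine trans to CO2Me) | CC(C)(C)[Si](C)(C)OC/C(C(=O)OC)=C(\I)[C@@H](OC(=O)/C=C(\C)CO[Si](C)(C)C(C)(C)C)C[C@H](C)C1=CC(=O)[C@](C)(CC(=O)SCC)O1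
F5 | step 11 | 7(11)E isomer of 20 (ketone trans to CO2Me) | C/C(=C\C(=O)O[C@H]1C[C@H](C)C2=CC(=O)[C@](C)(CC(=O)/C1=C(\CO[Si](C)(C)C(C)(C)C)C(=O)OC)O2)CO[Si](C)(C)C(C)(C)C
F6 | step 12 | methyl (2Z,4S,6S)-4-{[(2E)-4-(tert-butyldimethylsilyloxy)-3-methylbut-2-enoyl]oxy}-2-[(tert-butyldimethylsilyloxy)methyl]-6-[(5S)-5-[2-(ethylsulfanyl)-2-oxoethyl]-5-methyl-4-oxo-4,5-dihydrofuran-2-yl]-3-(trimethylstannyl)hept-2-enoate | CC(C)(C)[Si](C)(C)OC/C(C(=O)OC)=C(/[Sn](C)(C)C)[C@@H](OC(=O)/C=C(\C)CO[Si](C)(C)C(C)(C)C)C[C@H](C)C1=CC(=O)[C@](C)(CC(=O)SCC)O1
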